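## Retrosynthetic overview

1. Target 14 ⇐ tri-O-benzyl flavanone 13 by hydrogenolysis (last step).
2. 13 ⇐ 2'-hydroxychalcone 12: ring C is closed last by an enantioselective C2–O1 oxa-Michael addition (new catalytic step). Rings A, B and the 4-hydroxyphenyl ring are bought as aromatics.
3. 12 ⇐ aldehyde 9 + acetophenone 11 (Claisen–Schmidt, Cα=Cβ).
4. 9 ⇐ syringaldehyde 3 + α-bromo β-keto ester 4: the C8–O4' ether bond is made by phenoxide SN2. The threo (R,R) pair C7/C8 is then set in one step by syn-selective transfer hydrogenation with dynamic kinetic resolution, followed by ester → CH2OH and ArCH2OH → ArCHO.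
5. 4 ⇐ 4'-benzyloxyacetophenone 1 + dimethyl carbonate; 11 ⇐ 2,4,6-trihydroxyacetophenone 10.

Target stereochemistry planned for: flavanone C2 = S; side chain C1 (benzylic carbinol) = R, C2 (aryloxy carbon) = R, i.e. threo.

Catalyst C1 (step 8): 1-[3,5-bis(trifluoromethyl)phenyl]-3-(3,3-dimethyl-1-{[tris(4-methoxyphenyl)-λ5-phosphanylidene]amino}butan-2-yl)thiourea, a bifunctional iminophosphorane–thiourea (BIMP) organocatalyst from tert-leucine. SMILES (configuration not encoded): FC(F)(F)c1cc(NC(=S)NC(CN=P(c2ccc(OC)cc2)(c2ccc(OC)cc2)c2ccc(OC)cc2)C(C)(C)C)cc(C(F)(F)F)c1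

By C1 is meant whichever antipode gives the 2S flavanone; a pilot run on a side-chain-free model chalcone settles the sense, and the catalyst (from D- or L-tert-leucine) is chosen accordingly.

## Route

Step 1
Reactants: 1 1-[4-(benzyloxy)phenyl]ethan-1-one
Product: 2 methyl 3-[4-(benzyloxy)phenyl]-3-oxopropanoate
Conditions: NaH (2.2 equiv), dimethyl carbonate (3 equiv), THF, reflux, 3 h; then aq. HCl
Reagents that add atoms: dimethyl carbonate COC(=O)OC
Why: Crossed Claisen condensation (C-acylation of the ketone enolate), driven to completion by irreversible deprotonation of the β-keto ester; no stereocentre is formed.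

Step 2
Reactants: 2 methyl 3-[4-(benzyloxy)phenyl]-3-oxopropanoate; 3 4-hydroxy-3,5-dimethoxybenzaldehyde (syringaldehyde)
Product: 5 methyl 3-[4-(benzyloxy)phenyl]-2-(4-formyl-2,6-dimethoxyphenoxy)-3-oxopropanoate, via α-bromo β-keto ester 4 (not isolated)
Conditions: Br2 (1.0 equiv), MeCN, 0 °C, 30 min; then 3 (1.05 equiv), K2CO3 (3 equiv), rt, 12 h
Reagents that add atoms: bromine BrBr (bromine atom carried by 4 only)
Why: α-Bromination of the enolised β-keto ester, then Williamson-type SN2 O-alkylation of the syringaldehyde phenoxide at the doubly activated α-carbon, forms the C8–O4' bond; the new centre is racemic and stays labile, which step 3 exploits.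

Step 3
Reactants: 5 methyl 3-[4-(benzyloxy)phenyl]-2-(4-formyl-2,6-dimethoxyphenoxy)-3-oxopropanoate
Product: 7 methyl (2S,3R)-3-[4-(benzyloxy)phenyl]-3-hydroxy-2-[4-(hydroxymethyl)-2,6-dimethoxyphenoxy]propanoate, via hydroxymethyl β-keto ester 6 (not isolated)
Conditions: RuCl[(S,S)-TsDPEN](p-cymene) (2 mol %), HCO2H/Et3N 5:2 (6 equiv HCO2H), CH2Cl2, 35 °C, 24 h
Reagents that add atoms: none
Why: Noyori-type asymmetric transfer hydrogenation with dynamic kinetic resolution: the α-centre epimerises fast through the enol while the (S,S)-catalyst reduces one epimer on one ketone face (aryl ketone → 3R), giving the syn (threo) 2S,3R product as is typical for α-alkoxy β-keto esters; the aldehyde is reduced to ArCH2OH in the same pot, which is harmless because step 4 would reduce it anyway.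

Step 4
Reactants: 7 methyl (2S,3R)-3-[4-(benzyloxy)phenyl]-3-hydroxy-2-[4-(hydroxymethyl)-2,6-dimethoxyphenoxy]propanoate
Product: 8 (1R,2R)-1-[4-(benzyloxy)phenyl]-2-[4-(hydroxymethyl)-2,6-dimethoxyphenoxy]propane-1,3-diol
Conditions: LiBH4 (3 equiv), THF, 0 °C → rt; aq. NH4Cl
Reagents that add atoms: none
Why: Borohydride reduction of the activated α-aryloxy ester to the primary alcohol; no bond at either stereocentre is touched (the descriptor at the aryloxy carbon changes from S to R only because CH2OH ranks below the carbinol carbon).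

Step 5
Reactants: 8 (1R,2R)-1-[4-(benzyloxy)phenyl]-2-[4-(hydroxymethyl)-2,6-dimethoxyphenoxy]propane-1,3-diol
Product: 9 4-{[(1R,2R)-1-[4-(benzyloxy)phenyl]-1,3-dihydroxypropan-2-yl]oxy}-3,5-dimethoxybenzaldehyde
Conditions: [Cu(MeCN)4]OTf (5 mol %), 2,2'-bipyridine (5 mol %), TEMPO (5 mol %), N-methylimidazole (10 mol %), air, MeCN, rt, 1–2 h
Reagents that add atoms: none
Why: Stahl-type copper/TEMPO aerobic oxidation is fastest for primary benzylic alcohols, slow for primary aliphatic ones and inert toward secondary alcohols, so only ArCH2OH returns to the aldehyde.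

Step 6
Reactants: 10 1-(2,4,6-trihydroxyphenyl)ethan-1-one
Product: 11 1-[2,4-bis(benzyloxy)-6-hydroxyphenyl]ethan-1-one
Conditions: BnBr (2.1 equiv), K2CO3 (2.2 equiv), DMF, rt, 12 h
Reagents that add atoms: benzyl bromide BrCc1ccccc1
Why: Williamson benzylation stops at the di-ether because the remaining ortho hydroxyl is held in a strong hydrogen bond to the acetyl carbonyl.

Step 7
Reactants: 9 4-{[(1R,2R)-1-[4-(benzyloxy)phenyl]-1,3-dihydroxypropan-2-yl]oxy}-3,5-dimethoxybenzaldehyde; 11 1-[2,4-bis(benzyloxy)-6-hydroxyphenyl]ethan-1-one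
Product: 12 (E)-1-[2,4-bis(benzyloxy)-6-hydroxyphenyl]-3-(4-{[(1R,2R)-1-[4-(benzyloxy)phenyl]-1,3-dihydroxypropan-2-yl]oxy}-3,5-dimethoxyphenyl)prop-2-en-1-one
Conditions: KOH (10 equiv, 50 % aq.), EtOH, rt, 48 h; then cold aq. HCl to pH 5; chromatography to remove any flavanone
Reagents that add atoms: none
Why: Claisen–Schmidt (crossed aldol) condensation of a non-enolisable aldehyde gives the E-enone by E1cB dehydration; the two carbinol centres are not acidic and are untouched.

Step 8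
Reactants: 12 (E)-1-[2,4-bis(benzyloxy)-6-hydroxyphenyl]-3-(4-{[(1R,2R)-1-[4-(benzyloxy)phenyl]-1,3-dihydroxypropan-2-yl]oxy}-3,5-dimethoxyphenyl)prop-2-en-1-one
Product: 13 (2S)-5,7-bis(benzyloxy)-2-(4-{[(1R,2R)-1-[4-(benzyloxy)phenyl]-1,3-dihydroxypropan-2-yl]oxy}-3,5-dimethoxyphenyl)-2,3-dihydro-4H-chromen-4-one
Conditions: C1 (10 mol %, the enantiomer that furnishes 2S), toluene/CH2Cl2 2:1, −20 °C, 24–48 h; AcOH quench at −20 °C
Reagents that add atoms: none
Why: Proposed new method: the iminophosphorane deprotonates the 2'-phenol of 12 to a tight chiral iminophosphonium phenoxide ion pair while the thiourea binds the enone carbonyl, so the 6-endo-trig oxa-Michael C–O bond formation occurs in a chiral pocket that exposes one enone face and sets C2 (S, catalyst control, the side-chain centres being remote); the enolate is then protonated by the P=N–H+ group. Because the flavanone C3–H is far less acidic than the chalcone phenol, the base stays bound to unreacted 12 and retro-Michael racemisation is suppressed until full conversion, when acid quenches it. The closest known reaction types are BIMP-catalysed intramolecular oxa-Michael additions of alcohols to unsaturated esters and amides, and cinchona–thiourea cyclisations of α-carboxylated 2'-hydroxychalcones.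

Step 9
Reactants: 13 (2S)-5,7-bis(benzyloxy)-2-(4-{[(1R,2R)-1-[4-(benzyloxy)phenyl]-1,3-dihydroxypropan-2-yl]oxy}-3,5-dimethoxyphenyl)-2,3-dihydro-4H-chromen-4-one
Product: 14 (2S)-2-(4-{[(1R,2R)-1,3-dihydroxy-1-(4-hydroxyphenyl)propan-2-yl]oxy}-3,5-dimethoxyphenyl)-5,7-dihydroxy-2,3-dihydro-4H-chromen-4-one
Conditions: H2 (1 atm), Pd/C (10 wt %), EtOAc/MeOH 1:1, rt, 2–4 h, stopped after uptake of 3 equiv H2
Reagents that add atoms: none
Why: Catalytic hydrogenolysis cleaves the three benzyl aryl ethers much faster than the benzylic C–OH or the flavanone C2–O bond under neutral conditions, and no stereocentre is touched.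

## Compound list

1 | 1-[4-(benzyloxy)phenyl]ethan-1-one | CC(=O)c1ccc(OCc2ccccc2)cc1 | starting material
2 | methyl 3-[4-(benzyloxy)phenyl]-3-oxopropanoate | COC(=O)CC(=O)c1ccc(OCc2ccccc2)cc1 | intermediate
3 | 4-hydroxy-3,5-dimethoxybenzaldehyde (syringaldehyde) | COc1cc(C=O)cc(OC)c1O | starting material
4 | methyl 3-[4-(benzyloxy)phenyl]-2-bromo-3-oxopropanoate (racemic) | COC(=O)C(Br)C(=O)c1ccc(OCc2ccccc2)cc1 | intermediate (not isolated)
5 | methyl 3-[4-(benzyloxy)phenyl]-2-(4-formyl-2,6-dimethoxyphenoxy)-3-oxopropanoate (racemic, labile centre) | COC(=O)C(Oc1c(OC)cc(C=O)cc1OC)C(=O)c1ccc(OCc2ccccc2)cc1 | intermediate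
6 | methyl 3-[4-(benzyloxy)phenyl]-2-[4-(hydroxymethyl)-2,6-dimethoxyphenoxy]-3-oxopropanoate (racemic, labile centre) | COC(=O)C(Oc1c(OC)cc(CO)cc1OC)C(=O)c1ccc(OCc2ccccc2)cc1 | intermediate (not isolated)
7 | methyl (2S,3R)-3-[4-(benzyloxy)phenyl]-3-hydroxy-2-[4-(hydroxymethyl)-2,6-dimethoxyphenoxy]propanoate | COc1cc(CO)cc(OC)c1O[C@H](C(=O)OC)[C@H](O)c1ccc(OCc2ccccc2)cc1 | intermediate
8 | (1R,2R)-1-[4-(benzyloxy)phenyl]-2-[4-(hydroxymethyl)-2,6-dimethoxyphenoxy]propane-1,3-diol | COc1cc(CO)cc(OC)c1O[C@H](CO)[C@H](O)c1ccc(OCc2ccccc2)cc1 | intermediate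
9 | 4-{[(1R,2R)-1-[4-(benzyloxy)phenyl]-1,3-dihydroxypropan-2-yl]oxy}-3,5-dimethoxybenzaldehyde | COc1cc(C=O)cc(OC)c1O[C@H](CO)[C@H](O)c1ccc(OCc2ccccc2)cc1 | intermediate
10 | 1-(2,4,6-trihydroxyphenyl)ethan-1-one | CC(=O)c1c(O)cc(O)cc1O | starting material
11 | 1-[2,4-bis(benzyloxy)-6-hydroxyphenyl]ethan-1-one | CC(=O)c1c(O)cc(OCc2ccccc2)cc1OCc1ccccc1 | intermediate
12 | (E)-1-[2,4-bis(benzyloxy)-6-hydroxyphenyl]-3-(4-{[(1R,2R)-1-[4-(benzyloxy)phenyl]-1,3-dihydroxypropan-2-yl]oxy}-3,5-dimethoxyphenyl)prop-2-en-1-one | COc1cc(/C=C/C(=O)c2c(O)cc(OCc3ccccc3)cc2OCc2ccccc2)cc(OC)c1O[C@H](CO)[C@H](O)c1ccc(OCc2ccccc2)cc1 | intermediate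
13 | (2S)-5,7-bis(benzyloxy)-2-(4-{[(1R,2R)-1-[4-(benzyloxy)phenyl]-1,3-dihydroxypropan-2-yl]oxy}-3,5-dimethoxyphenyl)-2,3-dihydro-4H-chromen-4-one | COc1cc([C@@H]2CC(=O)c3c(OCc4ccccc4)cc(OCc4ccccc4)cc3O2)cc(OC)c1O[C@H](CO)[C@H](O)c1ccc(OCc2ccccc2)cc1 | intermediate
14 | (2S)-2-(4-{[(1R,2R)-1,3-dihydroxy-1-(4-hydroxyphenyl)propan-2-yl]oxy}-3,5-dimethoxyphenyl)-5,7-dihydroxy-2,3-dihydro-4H-chromen-4-one | COc1cc([C@@H]2CC(=O)c3c(O)cc(O)cc3O2)cc(OC)c1O[C@H](CO)[C@H](O)c1ccc(O)cc1 | target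

## Step count and risks

Total step count: 9. Longest linear sequence: 8 (steps 1–5 and 7–9; step 6 is a one-step side branch).

The three steps most likely to fail:

Step 8 (proposed new oxa-Michael; risk of low ee or erosion by retro-Michael). The fallback sets out from 12 and comes back at 13. Thermal, non-selective cyclisation of 12 with NaOAc in refluxing EtOH gives 13 together with its C2 epimer, (2R)-5,7-bis(benzyloxy)-2-(4-{[(1R,2R)-1-[4-(benzyloxy)phenyl]-1,3-dihydroxypropan-2-yl]oxy}-3,5-dimethoxyphenyl)-2,3-dihydro-4H-chromen-4-one F6. The two epimers are separated by preparative HPLC on a chiral stationary phase, and F6 is reopened to 12 with KOH/EtOH at rt and recycled.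

Step 3 (dynamic kinetic resolution on a β-keto ester carrying a bulky 2,6-dimethoxyaryloxy group; risk of low syn:anti ratio or ee). The fallback sets out from 3 and comes back at 8, replacing steps 2–4 by auxiliary control.
- NaBH4/MeOH reduces 3 to 4-(hydroxymethyl)-2,6-dimethoxyphenol F1.
- Its phenoxide (K2CO3, NaI, acetone) is alkylated by (S)-4-benzyl-3-(chloroacetyl)oxazolidin-2-one to give (4S)-4-benzyl-3-{[4-(hydroxymethyl)-2,6-dimethoxyphenoxy]acetyl}-1,3-oxazolidin-2-one F2, so the ether bond is still made by phenoxide SN2.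
- Bu2BOTf (2.2 equiv, the extra equivalent masking the free CH2OH as its borinate) and i-Pr2NEt in CH2Cl2 at −78 °C, then 4-(benzyloxy)benzaldehyde, give the Evans syn-aldol adduct (4S)-4-benzyl-3-[(2S,3R)-3-[4-(benzyloxy)phenyl]-3-hydroxy-2-[4-(hydroxymethyl)-2,6-dimethoxyphenoxy]propanoyl]-1,3-oxazolidin-2-one F3.
- LiBH4 in THF/H2O at 0 °C removes the auxiliary reductively and gives 8.

Step 5 (chemoselective oxidation of one of three hydroxyls; risk of oxidising the C3 primary or the benzylic secondary alcohol). The fallback sets out from 8 and comes back at 9, replacing selectivity by protection.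
- 2,2-Dimethoxypropane and PPTS in acetone tie up the 1,3-diol as (4-{[(4R,5R)-4-[4-(benzyloxy)phenyl]-2,2-dimethyl-1,3-dioxan-5-yl]oxy}-3,5-dimethoxyphenyl)methanol F4.
- MnO2 in CH2Cl2 oxidises the only free (benzylic) alcohol to 4-{[(4R,5R)-4-[4-(benzyloxy)phenyl]-2,2-dimethyl-1,3-dioxan-5-yl]oxy}-3,5-dimethoxybenzaldehyde F5.
- 80 % aq. AcOH at rt removes the acetonide and gives 9.

## Further compounds

F1 | step 3 | 4-(hydroxymethyl)-2,6-dimethoxyphenol | COc1cc(CO)cc(OC)c1O
F2 | step 3 | (4S)-4-benzyl-3-{[4-(hydroxymethyl)-2,6-dimethoxyphenoxy]acetyl}-1,3-oxazolidin-2-one | COc1cc(CO)cc(OC)c1OCC(=O)N1[C@@H](Cc2ccccc2)COC1=O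
F3 | step 3 | (4S)-4-benzyl-3-[(2S,3R)-3-[4-(benzyloxy)phenyl]-3-hydroxy-2-[4-(hydroxymethyl)-2,6-dimethoxyphenoxy]propanoyl]-1,3-oxazolidin-2-one | COc1cc(CO)cc(OC)c1O[C@H](C(=O)N1[C@@H](Cc2ccccc2)COC1=O)[C@H](O)c1ccc(OCc2ccccc2)cc1
F4 | step 5 | (4-{[(4R,5R)-4-[4-(benzyloxy)phenyl]-2,2-dimethyl-1,3-dioxan-5-yl]oxy}-3,5-dimethoxyphenyl)methanol | COc1cc(CO)cc(OC)c1O[C@@H]1COC(C)(C)O[C@@H]1c1ccc(OCc2ccccc2)cc1
F5 | step 5 | 4-{[(4R,5R)-4-[4-(benzyloxy)phenyl]-2,2-dimethyl-1,3-dioxan-5-yl]oxy}-3,5-dimethoxybenzaldehyde | COc1cc(C=O)cc(OC)c1O[C@@H]1COC(C)(C)O[C@@H]1c1ccc(OCc2ccccc2)cc1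
F6 | step 8 | (2R)-5,7-bis(benzyloxy)-2-(4-{[(1R,2R)-1-[4-(benzyloxy)phenyl]-1,3-dihydroxypropan-2-yl]oxy}-3,5-dimethoxyphenyl)-2,3-dihydro-4H-chromen-4-one | COc1cc([C@H]2CC(=O)c3c(OCc4ccccc4)cc(OCc4ccccc4)cc3O2)cc(OC)c1O[C@H](CO)[C@H](O)c1ccc(OCc2ccccc2)cc1
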